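**Plan**

Ring atoms: C1 carries the aryl group and the oxygen, C2 is the CMe2 carbon, C3 and C4 are CH2.

- Cuts, in order: the angelate C–O(acyl) bond; the four O-methyl masks of the naphthazarin; the C4–H bond (back to an epoxide); the C1–O and C4–O bonds of that epoxide (back to the C1=C4 alkene); the alkene (back to a tertiary carbinol); the C1–aryl bond (aryllithium plus 2,2-dimethylcyclobutanone).
- Forward: the masked naphthalene is brominated and joined through C1 to the intact four-membered ring; dehydration gives the aryl cyclobutene; the oxirane is closed on C1=C4 and opened by hydride at C4; the tertiary alkoxide is angeloylated; the naphthazarin is unmasked last.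
- Enabling feature: C1 bears both aryl and oxygen, C4 is a CH2 and C2 is quaternary. C1=C4 is therefore the only alkene the ring can hold at C1, and it is a flat, aryl-conjugated trisubstituted olefin whose epoxidation puts oxygen on C1.
- Stereochemistry: the single stereocentre (C1, R) is set by a chiral dioxirane in the epoxidation; the C1–O bond is never broken afterwards.

Key step: step 5

Remark 1: the sense of induction is taken from 1-phenylcyclohexene, whose (R,R)-oxide arises with the D-fructose-derived ketone and maps onto the (1R,4R)-epoxide needed here; if the cyclobutene responds in the opposite sense, the enantiomeric ketone (from L-sorbose) would be used in step 5 and nothing else changes.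

Remark 2: the target is one of two rapidly interconverting naphthazarin ring tautomers, so it does not matter which ring of the masked naphthalene ends as the quinone.

**Route**

Step 1
Reactants: 1 naphthazarin (5,8-dihydroxynaphthalene-1,4-dione)
Product: 3 1,4,5,8-tetramethoxynaphthalene, via naphthalene-1,4,5,8-tetrol 2 (not isolated)
Conditions: Na2S2O4, Bu4NBr (cat.), THF/H2O, rt, N2; then NaOH, Me2SO4, rt
Reagents that add atoms: dimethyl sulfate, COS(=O)(=O)OC
Why: Dithionite reduces the quinone to the tetrol, whose phenoxides are O-methylated in the same flask (Williamson-type alkylation under phase-transfer conditions) before air can reoxidise them.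

Step 2
Reactants: 3 1,4,5,8-tetramethoxynaphthalene
Product: 4 2-bromo-1,4,5,8-tetramethoxynaphthalene
Conditions: NBS (1.0 equiv), CH2Cl2, rt, dark
Reagents that add atoms: N-bromosuccinimide, O=C1CCC(=O)N1Br
Why: Electrophilic aromatic bromination; the four free ring positions are equivalent and each lies ortho to a methoxy group, so one equivalent of NBS should give a single monobromide.

Step 3
Reactants: 4 2-bromo-1,4,5,8-tetramethoxynaphthalene; 5 2,2-dimethylcyclobutan-1-one
Product: 7 rac-2,2-dimethyl-1-(1,4,5,8-tetramethoxynaphthalen-2-yl)cyclobutan-1-ol, via (1,4,5,8-tetramethoxynaphthalen-2-yl)lithium 6 (not isolated)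
Conditions: n-BuLi, THF, −78 °C; then 5, −78 to 0 °C; H2O
Reagents that add atoms: none
Why: Bromine–lithium exchange followed by 1,2-addition of the aryllithium to the strained cyclobutanone carbonyl, where relief of angle strain favours addition over enolisation despite the adjacent gem-dimethyl group; the carbinol is racemic and its stereocentre is erased in step 4.

Step 4
Reactants: 7 rac-2,2-dimethyl-1-(1,4,5,8-tetramethoxynaphthalen-2-yl)cyclobutan-1-ol
Product: 8 2-(4,4-dimethylcyclobut-1-en-1-yl)-1,4,5,8-tetramethoxynaphthalene
Conditions: Burgess reagent, THF, 50 °C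
Reagents that add atoms: none
Why: Burgess dehydration through the tertiary sulfamate ester (syn-elimination or ion-pair E1) under non-acidic conditions; C2 is quaternary, so the only β-hydrogens are on C4 and the C1=C4 alkene is the sole possible olefin.

Step 5
Reactants: 8 2-(4,4-dimethylcyclobut-1-en-1-yl)-1,4,5,8-tetramethoxynaphthalene
Product: 9 (1R,4R)-2,2-dimethyl-1-(1,4,5,8-tetramethoxynaphthalen-2-yl)-5-oxabicyclo[2.1.0]pentane
Conditions: 1,2:4,5-di-O-isopropylidene-β-D-erythro-2,3-hexodiulo-2,6-pyranose (30 mol %), KHSO5 (as 2KHSO5·KHSO4·K2SO4), K2CO3, Bu4NHSO4 (cat.), MeCN/CH2(OMe)2/aq. Na2B4O7–Na2H2EDTA buffer (pH 10.5), 0 °C; cold base-washed extraction, no chromatography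
Reagents that add atoms: potassium peroxymonosulfate (KHSO5), [K+].[O-]S(=O)(=O)OO
Why: KHSO5 converts the ketone into a chiral dioxirane, which transfers one oxygen atom concertedly to the C1=C4 bond through a spiro transition state and regenerates the ketone. The closest known reaction is the Shi epoxidation of 1-arylcycloalkenes and other trisubstituted styrene-type olefins. The oxirane closes in a single syn [2+1] oxygen-atom addition, both C–O bonds forming on one face, so the bicycle is necessarily cis-fused. C1 and C4 are set together by the catalyst, which keeps the aryl group and the ring CH2 (C3) away from its fused dioxolane in the spiro arrangement while the gem-dimethyl group on C2 penalises the competing planar arrangement; the configuration at C4 follows from that at C1 and is removed in step 6. The step needs face selectivity, oxidation of the alkene in preference to the electron-rich arene, and survival of the acid-labile benzylic epoxide; the strained conjugated alkene is the most nucleophilic site, and the pH 10.5 buffer, low temperature and immediate use of the crude epoxide should keep it from ionising at C1.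

Step 6
Reactants: 9 (1R,4R)-2,2-dimethyl-1-(1,4,5,8-tetramethoxynaphthalen-2-yl)-5-oxabicyclo[2.1.0]pentane
Product: 10 (1R)-2,2-dimethyl-1-(1,4,5,8-tetramethoxynaphthalen-2-yl)cyclobutan-1-ol
Conditions: LiEt3BH, THF, 0 °C to rt; H2O
Reagents that add atoms: none
Why: SN2 epoxide opening by a nucleophilic, non-Lewis-acidic hydride at the secondary carbon C4, anti to the C4–O bond and driven by release of bicyclic strain; the tertiary, neopentyl-type benzylic C1 is inaccessible, so the C1–O bond and its configuration are retained.

Step 7
Reactants: 11 angelic acid ((2Z)-2-methylbut-2-enoic acid), two molecules per molecule of anhydride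
Product: 12 angelic anhydride ((2Z)-2-methylbut-2-enoic anhydride)
Conditions: 11 (2.0 equiv), DCC (1.0 equiv), CH2Cl2, 0 °C to rt; filtration
Reagents that add atoms: angelic acid (the second molecule of 11), C/C=C(/C)C(=O)O
Why: Carbodiimide-mediated dehydration in which one molecule of acid is activated as the O-acylisourea and acylated by a second molecule gives the symmetric anhydride under neutral conditions at or below room temperature, which should leave both Z double bonds unchanged.

Step 8
Reactants: 10 (1R)-2,2-dimethyl-1-(1,4,5,8-tetramethoxynaphthalen-2-yl)cyclobutan-1-ol; 12 angelic anhydride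
Product: 14 (1R)-2,2-dimethyl-1-(1,4,5,8-tetramethoxynaphthalen-2-yl)cyclobutyl (2Z)-2-methylbut-2-enoate, via lithium alkoxide 13 (not isolated)
Conditions: LiN(SiMe3)2 (1.0 equiv), THF, −78 to 0 °C; then 12, 0 °C to rt; H2O
Reagents that add atoms: none
Why: Nucleophilic acyl substitution of the preformed lithium alkoxide on the anhydride, with no excess base and no nucleophilic amine catalyst present, should avoid Z-to-E isomerisation of the angeloyl group; C1 is untouched because its C–O bond is not broken, and acylation also blocks oxidative ring opening of the cyclobutanol in step 9.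

Step 9
Reactants: 14 (1R)-2,2-dimethyl-1-(1,4,5,8-tetramethoxynaphthalen-2-yl)cyclobutyl (2Z)-2-methylbut-2-enoate
Product: 18 (1R)-1-(5,8-dihydroxy-1,4-dioxo-1,4-dihydronaphthalen-2-yl)-2,2-dimethylcyclobutyl (2Z)-2-methylbut-2-enoate (CNP0326301.1), via dimethoxyquinone 15 (not isolated), via isomeric dimethoxyquinone 16 (not isolated), via tetrone 17 (not isolated)
Conditions: AgO (10 equiv), 6 M HNO3 added last, 1,4-dioxane, rt; then aq. Na2S2O4
Reagents that add atoms: water, O
Why: Oxidative demethylation by divalent silver turns each para-dimethoxy ring into a quinone by electron transfer, ipso attack of water and loss of methanol; whichever ring reacts first (15 or 16), the second oxidation converges on tetrone 17, which dithionite reduces by two electrons to the naphthazarin, while the electron-poor angelate, the cyclobutane and the C1–O bond (deactivated towards ionisation once a quinone ring is attached) should not be affected.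

**Compound list**

1 | naphthazarin (5,8-dihydroxynaphthalene-1,4-dione) | O=C1C=CC(=O)c2c(O)ccc(O)c12 | starting material
2 | naphthalene-1,4,5,8-tetrol | Oc1ccc(O)c2c(O)ccc(O)c12 | intermediate
3 | 1,4,5,8-tetramethoxynaphthalene | COc1ccc(OC)c2c(OC)ccc(OC)c12 | intermediate
4 | 2-bromo-1,4,5,8-tetramethoxynaphthalene | COc1cc(Br)c(OC)c2c(OC)ccc(OC)c12 | intermediate
5 | 2,2-dimethylcyclobutan-1-one | CC1(C)CCC1=O | starting material
6 | (1,4,5,8-tetramethoxynaphthalen-2-yl)lithium | [Li]c1cc(OC)c2c(OC)ccc(OC)c2c1OC | intermediate
7 | rac-2,2-dimethyl-1-(1,4,5,8-tetramethoxynaphthalen-2-yl)cyclobutan-1-ol | CC1(C)CCC1(O)c1cc(OC)c2c(OC)ccc(OC)c2c1OC | intermediate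
8 | 2-(4,4-dimethylcyclobut-1-en-1-yl)-1,4,5,8-tetramethoxynaphthalene | CC1(C)CC=C1c1cc(OC)c2c(OC)ccc(OC)c2c1OC | intermediate
9 | (1R,4R)-2,2-dimethyl-1-(1,4,5,8-tetramethoxynaphthalen-2-yl)-5-oxabicyclo[2.1.0]pentane | O1[C@@H]2CC(C)(C)[C@]12c1cc(OC)c2c(OC)ccc(OC)c2c1OC | intermediate
10 | (1R)-2,2-dimethyl-1-(1,4,5,8-tetramethoxynaphthalen-2-yl)cyclobutan-1-ol | O[C@]1(c2cc(OC)c3c(OC)ccc(OC)c3c2OC)CCC1(C)C | intermediate
11 | angelic acid ((2Z)-2-methylbut-2-enoic acid) | C/C=C(/C)C(=O)O | starting material
12 | angelic anhydride ((2Z)-2-methylbut-2-enoic anhydride) | C/C=C(/C)C(=O)OC(=O)C(/C)=C\C | intermediate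
13 | lithium (1R)-2,2-dimethyl-1-(1,4,5,8-tetramethoxynaphthalen-2-yl)cyclobutan-1-olate | [Li+].[O-][C@]1(c2cc(OC)c3c(OC)ccc(OC)c3c2OC)CCC1(C)C | intermediate
14 | (1R)-2,2-dimethyl-1-(1,4,5,8-tetramethoxynaphthalen-2-yl)cyclobutyl (2Z)-2-methylbut-2-enoate | C/C=C(/C)C(=O)O[C@]1(c2cc(OC)c3c(OC)ccc(OC)c3c2OC)CCC1(C)C | intermediate
15 | (1R)-1-(1,4-dimethoxy-5,8-dioxo-5,8-dihydronaphthalen-2-yl)-2,2-dimethylcyclobutyl (2Z)-2-methylbut-2-enoate | C/C=C(/C)C(=O)O[C@]1(c2cc(OC)c3C(=O)C=CC(=O)c3c2OC)CCC1(C)C | intermediate
16 | (1R)-1-(5,8-dimethoxy-1,4-dioxo-1,4-dihydronaphthalen-2-yl)-2,2-dimethylcyclobutyl (2Z)-2-methylbut-2-enoate | C/C=C(/C)C(=O)O[C@]1(C2=CC(=O)c3c(OC)ccc(OC)c3C2=O)CCC1(C)C | intermediate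
17 | (1R)-2,2-dimethyl-1-(1,4,5,8-tetraoxo-1,4,5,8-tetrahydronaphthalen-2-yl)cyclobutyl (2Z)-2-methylbut-2-enoate | C/C=C(/C)C(=O)O[C@]1(C2=CC(=O)C3=C(C2=O)C(=O)C=CC3=O)CCC1(C)C | intermediate
18 | (1R)-1-(5,8-dihydroxy-1,4-dioxo-1,4-dihydronaphthalen-2-yl)-2,2-dimethylcyclobutyl (2Z)-2-methylbut-2-enoate (CNP0326301.1) | C/C=C(/C)C(=O)O[C@]1(C2=CC(=O)c3c(O)ccc(O)c3C2=O)CCC1(C)C | target

**Step count**

Total: 9 steps. Longest linear sequence: 8 steps (steps 1–6, 8 and 9, from naphthazarin); step 7 is a one-step side branch that consumes two molecules of angelic acid per molecule of anhydride.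

**Steps most likely to fail**

Step 5. The benzylic C1–O bond of the epoxide may ionise under the donor effect of the tetramethoxynaphthyl group, and the epoxide may then rearrange by hydride shift or ring contraction before it can be reduced. Facial discrimination may also be weaker on the four-membered ring than on six-membered models. The fallback gives up catalyst control for separation. It sets out from racemic carbinol 7, which step 3 already delivers, and resolves it by preparative chromatography on an amylose-based chiral stationary phase (supercritical CO2/MeOH). This gives carbinol 10 directly, and the unwanted (1S)-2,2-dimethyl-1-(1,4,5,8-tetramethoxynaphthalen-2-yl)cyclobutan-1-ol F1 is set aside. The route is rejoined at 10, and steps 4–6 are bypassed.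

Step 9. The second ring is deactivated once the first has become a quinone, so its oxidation may stall. The electrophilic tetrone may be hydrated or degraded in aqueous acid, and the tertiary ester may be lost by acid-promoted ionisation before the first oxidation is complete. The fallback separates the two stages and makes the second one non-oxidative. It sets out from 14, which is oxidised only once with (NH4)2Ce(NO3)6 in MeCN/H2O at 0 °C to the mixture of dimethoxyquinones 15 and 16, now isolated. Each remaining methoxy group lies peri to a quinone carbonyl, and both are cleaved by chelation-controlled Lewis-acid dealkylation with BCl3 in CH2Cl2 at −78 °C. The route is rejoined at target 18, and the fallback passes only through listed compounds (none new, F0).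

Step 8. Acyl transfer to the hindered tertiary alkoxide, flanked by a quaternary carbon and an ortho-methoxy aryl group, may be slow. Longer exposure to base may then cause Z-to-E isomerisation to the tiglate or deconjugation through the dienolate. The fallback builds the Z-olefin on the ester instead of transferring it. It sets out from 10, which is esterified with 2-[bis(2,2,2-trifluoroethoxy)phosphoryl]propanoic acid, DCC and catalytic DMAP in CH2Cl2; the intermediate phosphonoketene is known to acylate hindered alcohols. This gives (1R)-2,2-dimethyl-1-(1,4,5,8-tetramethoxynaphthalen-2-yl)cyclobutyl 2-[bis(2,2,2-trifluoroethoxy)phosphoryl]propanoate F2 as a mixture of epimers at the phosphorus-bearing carbon. Still–Gennari olefination with acetaldehyde (KN(SiMe3)2, 18-crown-6, THF, −78 °C) should then give the Z-configured 2-methylbut-2-enoate, and the route is rejoined at 14.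

**Further compounds**

F1 | step 5 | (1S)-2,2-dimethyl-1-(1,4,5,8-tetramethoxynaphthalen-2-yl)cyclobutan-1-ol | O[C@@]1(c2cc(OC)c3c(OC)ccc(OC)c3c2OC)CCC1(C)C
F0 | step 9 | none | none
F2 | step 8 | (1R)-2,2-dimethyl-1-(1,4,5,8-tetramethoxynaphthalen-2-yl)cyclobutyl 2-[bis(2,2,2-trifluoroethoxy)phosphoryl]propanoate | CC(C(=O)O[C@]1(c2cc(OC)c3c(OC)ccc(OC)c3c2OC)CCC1(C)C)P(=O)(OCC(F)(F)F)OCC(F)(F)F
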